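**Plan**

1. Retrosynthesis: cut the CH2 bridge (C8–CH2 and CH2–C3 of the pyrone) to give a chromene acylphloroglucinol and 6-ethyl-4-hydroxy-5-methyl-2-pyrone; then cut the two phenol C–O bonds at C5 and C7 (back to C–F), the C6–acyl bond, the pyran C8a–O1 bond and the C4a–C4 bond.
2. Enabling feature: the benzene ring carries its oxygens on C5, C7 and C8a in a 1,3,5-pattern, so it maps onto a 2,4,6-trifluorophenyl ring in which C4a lies between two equivalent C–F carbons. Closing O1 onto either one gives the same 5,7-difluorochromene.
3. The two fluorines left over then flank only C6–H, which fixes the acyl group para to O1, and are afterwards exchanged for the C5 and C7 hydroxyls; C8 remains as the only free ring carbon for the bridge.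
4. Forward order: Sonogashira coupling, Z-semihydrogenation, pyran ring closure by C8a–O1 substitution, C6 lithiation/acylation, double F-to-O exchange, deallylation; the pyrone ring is made separately from a β-keto ester dianion; the halves are joined through a one-carbon Mannich linchpin.
5. Remark on stereochemistry: the target has no stereocentre and is achiral, so no enantiocontrol is needed. The only geometric requirement is the Z-alkene of the cyclisation precursor, set by syn-hydrogenation and kept as the ring C3=C4 bond.

Key step: step 3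

**Route**

Step 1
Reactants: 1 1,3,5-trifluoro-2-iodobenzene; 2 2-methylbut-3-yn-2-ol
Product: 3 2-methyl-4-(2,4,6-trifluorophenyl)but-3-yn-2-ol
Conditions: PdCl2(PPh3)2 (2 mol %), CuI (4 mol %), Et3N, THF, rt to 50 °C
Reagents that add atoms: none
Why: Sonogashira coupling; the electron-poor, fluorine-flanked C–I bond should undergo oxidative addition readily while the C–F bonds stay inert to Pd(0)/Cu(I).

Step 2
Reactants: 3 2-methyl-4-(2,4,6-trifluorophenyl)but-3-yn-2-ol
Product: 4 (3Z)-2-methyl-4-(2,4,6-trifluorophenyl)but-3-en-2-ol
Conditions: H2 (1 atm), Lindlar catalyst (Pd/CaCO3, Pb-poisoned), quinoline, EtOAc, rt, stopped after 1 equiv H2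
Reagents that add atoms: none
Why: Lindlar semihydrogenation adds H2 syn on the poisoned Pd surface, which should give the Z-alkene that holds the carbinol oxygen next to an ortho C–F carbon, without touching C–F bonds.

Step 3
Reactants: 4 (3Z)-2-methyl-4-(2,4,6-trifluorophenyl)but-3-en-2-ol
Product: 6 5,7-difluoro-2,2-dimethyl-2H-chromene, via sodium Z-alkenolate 5 (not isolated)
Conditions: NaH (1.3 equiv), DMF (0.05 M), 0 °C to 60 °C
Reagents that add atoms: none
Why: NaH converts the tertiary alcohol into alkoxide 5, whose oxygen adds to an ortho C–F carbon to give a Meisenheimer σ-complex with its charge on C4a, C6 and C8, stabilised inductively by the two remaining fluorines on C5 and C7; loss of fluoride restores the arene (addition–elimination SNAr). The closest known reaction type is the intramolecular SNAr O-arylation of polyfluoroarenes by tethered alkoxides, as used for chromans and dihydrobenzofurans. The pyran ring closes in a 6-exo-trig mode with respect to the C8a=C8 π-bond. No stereocentre is formed; the Z-geometry from step 2 becomes the ring cis-alkene C3=C4. The selectivity needed is ortho against para fluoride and one ortho fluoride against the other: the para fluorine is out of reach of the three-atom tether, and the two ortho C–F carbons are interconverted by rotation about the aryl–vinyl bond, so only one chromene can form. Dilution should suppress intermolecular substitution.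

Step 4
Reactants: 6 5,7-difluoro-2,2-dimethyl-2H-chromene
Product: 9 1-(5,7-difluoro-2,2-dimethyl-2H-chromen-6-yl)-2-methylpropan-1-one, via 6-lithiochromene 7 (not isolated), via lithium hemiaminal adduct 8 (not isolated)
Conditions: LDA (commercial solution, 1.1 equiv), THF, −78 °C; then i-PrC(O)N(OMe)Me, −78 °C to 0 °C; aq NH4Cl
Reagents that add atoms: N-methoxy-N-methylisobutyramide, CC(C)C(=O)N(C)OC
Why: Directed ortho-metalation followed by Weinreb ketone synthesis; of the two ring C–H bonds only C6–H is flanked by two fluorines and should be removed selectively at −78 °C, where the ortho-fluoroaryllithium does not lose LiF, and the chelated adduct 8 stops the acylation at the ketone.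

Step 5
Reactants: 9 1-(5,7-difluoro-2,2-dimethyl-2H-chromen-6-yl)-2-methylpropan-1-one
Product: 11 1-[2,2-dimethyl-5,7-bis(prop-2-en-1-yloxy)-2H-chromen-6-yl]-2-methylpropan-1-one, via 7-allyloxy-5-fluoro ketone 10 (not isolated)
Conditions: allyl alcohol (3 equiv), NaH (3 equiv), DMF, 0 °C to 60 °C
Reagents that add atoms: allyl alcohol (prop-2-en-1-ol), C=CCO
Why: Double SNAr; both fluorines are ortho to the ketone, which takes up the Meisenheimer charge, so sodium allyloxide should displace them in turn (the less hindered C7–F first), while the ring ether oxygen para to the ketone is a far poorer leaving group than fluoride.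

Step 6
Reactants: 11 1-[2,2-dimethyl-5,7-bis(prop-2-en-1-yloxy)-2H-chromen-6-yl]-2-methylpropan-1-one
Product: 12 1-(5,7-dihydroxy-2,2-dimethyl-2H-chromen-6-yl)-2-methylpropan-1-one
Conditions: Pd(PPh3)4 (5 mol %), morpholine (10 equiv), THF, rt
Reagents that add atoms: none
Why: Tsuji–Trost deallylation; Pd(0) ionises the primary allyl aryl ethers and morpholine captures the π-allyl units, which should free both phenols under neutral conditions that leave the acid-sensitive chromene intact, since its endocyclic tertiary C2–O bond is poorly aligned for ionisation.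

Step 7
Reactants: 13 ethyl 3-oxopentanoate
Product: 16 ethyl 4-methyl-3,5-dioxoheptanoate, via dilithium dienediolate 14 (not isolated), via tetrahedral Weinreb adduct 15 (not isolated)
Conditions: LDA (commercial solution, 2.1 equiv), THF, −78 °C to 0 °C; then EtC(O)N(OMe)Me, −78 °C to rt; 1 M HCl
Reagents that add atoms: N-methoxy-N-methylpropanamide, CCC(=O)N(C)OC
Why: γ-Acylation of a β-keto ester dianion; the γ-carbon of 14 is the more nucleophilic site, and the stable tetrahedral adduct 15 should prevent over-addition and proton transfer to unreacted dianion.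

Step 8
Reactants: 16 ethyl 4-methyl-3,5-dioxoheptanoate
Product: 17 6-ethyl-4-hydroxy-5-methyl-2H-pyran-2-one
Conditions: DBU (1.1 equiv), toluene, reflux; then 1 M HCl
Reagents that add atoms: none
Why: Base-mediated lactonisation; the C5 enolate oxygen attacks the ester in a 6-exo-trig acyl substitution, ethanol is lost and the product should settle as the 4-hydroxy-2-pyrone tautomer.

Step 9
Reactants: 17 6-ethyl-4-hydroxy-5-methyl-2H-pyran-2-one; 12 1-(5,7-dihydroxy-2,2-dimethyl-2H-chromen-6-yl)-2-methylpropan-1-one
Product: 20 3-{[5,7-dihydroxy-2,2-dimethyl-6-(2-methylpropanoyl)-2H-chromen-8-yl]methyl}-6-ethyl-4-hydroxy-5-methyl-2H-pyran-2-one, via pyrone Mannich base 18 (not isolated), via methylidene pyrandione 19 (not isolated)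
Conditions: (i) 17, CH2=NMe2+ I− (1.05 equiv), MeCN, rt; (ii) 12 (1.0 equiv), 70 °C
Reagents that add atoms: Eschenmoser's salt (N,N-dimethylmethylideneammonium iodide), C=[N+](C)C.[I-]
Why: Mannich reaction at the nucleophilic C3 of the 4-hydroxypyrone, thermal loss of dimethylamine to the methylidene dione 19, and Friedel–Crafts-type conjugate addition (carba-Betti-type coupling) of the phloroglucinol through C8, the only unsubstituted carbon of its ring.

**Compound list**

1 | 1,3,5-trifluoro-2-iodobenzene | Fc1cc(F)c(I)c(F)c1 | starting material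
2 | 2-methylbut-3-yn-2-ol | CC(C)(O)C#C | starting material
3 | 2-methyl-4-(2,4,6-trifluorophenyl)but-3-yn-2-ol | CC(C)(O)C#Cc1c(F)cc(F)cc1F | intermediate
4 | (3Z)-2-methyl-4-(2,4,6-trifluorophenyl)but-3-en-2-ol | CC(C)(O)/C=C\c1c(F)cc(F)cc1F | intermediate
5 | sodium (3Z)-2-methyl-4-(2,4,6-trifluorophenyl)but-3-en-2-olate | CC(C)([O-])/C=C\c1c(F)cc(F)cc1F.[Na+] | intermediate (not isolated)
6 | 5,7-difluoro-2,2-dimethyl-2H-chromene | CC1(C)C=Cc2c(F)cc(F)cc2O1 | intermediate
7 | (5,7-difluoro-2,2-dimethyl-2H-chromen-6-yl)lithium | [Li]c1c(F)cc2OC(C)(C)C=Cc2c1F | intermediate (not isolated)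
8 | lithium 1-(5,7-difluoro-2,2-dimethyl-2H-chromen-6-yl)-1-[methoxy(methyl)amino]-2-methylpropan-1-olate (racemic) | CC(C)C([O-])(N(C)OC)c1c(F)cc2OC(C)(C)C=Cc2c1F.[Li+] | intermediate (not isolated)
9 | 1-(5,7-difluoro-2,2-dimethyl-2H-chromen-6-yl)-2-methylpropan-1-one | CC(C)C(=O)c1c(F)cc2OC(C)(C)C=Cc2c1F | intermediate
10 | 1-[5-fluoro-2,2-dimethyl-7-(prop-2-en-1-yloxy)-2H-chromen-6-yl]-2-methylpropan-1-one | CC(C)C(=O)c1c(OCC=C)cc2OC(C)(C)C=Cc2c1F | intermediate (not isolated)
11 | 1-[2,2-dimethyl-5,7-bis(prop-2-en-1-yloxy)-2H-chromen-6-yl]-2-methylpropan-1-one | CC(C)C(=O)c1c(OCC=C)cc2OC(C)(C)C=Cc2c1OCC=C | intermediate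
12 | 1-(5,7-dihydroxy-2,2-dimethyl-2H-chromen-6-yl)-2-methylpropan-1-one | CC(C)C(=O)c1c(O)cc2OC(C)(C)C=Cc2c1O | intermediate
13 | ethyl 3-oxopentanoate | CCC(=O)CC(=O)OCC | starting material
14 | dilithium 1-ethoxypenta-1,3-diene-1,3-bis(olate) (dianion of 13, enolate geometry not defined) | CC=C([O-])C=C([O-])OCC.[Li+].[Li+] | intermediate (not isolated)
15 | dilithium salt of ethyl 5-hydroxy-5-[methoxy(methyl)amino]-4-methyl-3-oxoheptanoate (C2 enolate, C5 alkoxide; stereocentres not defined) | CCOC([O-])=CC(=O)C(C)C([O-])(CC)N(C)OC.[Li+].[Li+] | intermediate (not isolated)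
16 | ethyl 4-methyl-3,5-dioxoheptanoate (labile C4 centre, racemic and largely enolised) | CCC(=O)C(C)C(=O)CC(=O)OCC | intermediate
17 | 6-ethyl-4-hydroxy-5-methyl-2H-pyran-2-one | CCc1oc(=O)cc(O)c1C | intermediate
18 | 3-[(dimethylamino)methyl]-6-ethyl-4-hydroxy-5-methyl-2H-pyran-2-one | CCc1oc(=O)c(CN(C)C)c(O)c1C | intermediate (not isolated)
19 | 6-ethyl-5-methyl-3-methylidene-2H-pyran-2,4(3H)-dione | CCC1=C(C)C(=O)C(=C)C(=O)O1 | intermediate (not isolated)
20 | 3-{[5,7-dihydroxy-2,2-dimethyl-6-(2-methylpropanoyl)-2H-chromen-8-yl]methyl}-6-ethyl-4-hydroxy-5-methyl-2H-pyran-2-one | CCc1oc(=O)c(Cc2c(O)c(C(=O)C(C)C)c(O)c3c2OC(C)(C)C=C3)c(O)c1C | target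

**Summary**

Total step count: 9. Longest linear sequence: 7 (steps 1 to 6, then step 9).

Steps most likely to fail:

1. Step 5. After the first fluoride is exchanged, the new ortho-alkoxy group may twist the isobutyryl carbonyl out of the ring plane, so the second addition–elimination could stall; hydride transfer from the alkoxide to the ketone may also compete. Fallback: the oxygens are introduced on a smaller, coplanar activating group and the ketone is built afterwards. Setting out from compound 6, lithiation as in step 4 and quenching with DMF should give 5,7-difluoro-2,2-dimethyl-2H-chromene-6-carbaldehyde F1. Double substitution with sodium allyloxide (allyl alcohol, NaH, DMF) should give 2,2-dimethyl-5,7-bis(prop-2-en-1-yloxy)-2H-chromene-6-carbaldehyde F2. Addition of i-PrMgCl/CeCl3 in THF should give racemic 1-[2,2-dimethyl-5,7-bis(prop-2-en-1-yloxy)-2H-chromen-6-yl]-2-methylpropan-1-ol F3. Dess–Martin oxidation returns to the route at compound 11.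

2. Step 9. The methylidene dione 19 may be captured by a second molecule of pyrone 17 (symmetrical methylene-bis-pyrone) faster than by the hindered C8 of 12. Fallback: the electrophilic carbon is placed on the phloroglucinol half instead. Setting out from compound 12, Eschenmoser's salt in CH2Cl2 at rt should give the isolable phenolic Mannich base 1-{8-[(dimethylamino)methyl]-5,7-dihydroxy-2,2-dimethyl-2H-chromen-6-yl}-2-methylpropan-1-one F4, whose C8 is now blocked against self-coupling. Heating F4 with pyrone 17 in dioxane at 100 °C should expel dimethylamine, form the ortho-quinone methide and add C3 of the pyrone, returning to the route at compound 20.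

3. Step 3. Addition of the hindered tertiary alkoxide to a ring activated only inductively may be slow, so that intermolecular substitution at the para fluorine (oligomers) competes. Fallback: the pyran ring is built by the propargyl ether Claisen route. Setting out from compound 2, conc. HCl/CaCl2/CuCl at 0 °C should give 3-chloro-3-methylbut-1-yne F5. O-Alkylation of commercial 3,5-difluorophenol (Oc1cc(F)cc(F)c1) with K2CO3, KI and catalytic CuI in acetone should give 1,3-difluoro-5-[(2-methylbut-3-yn-2-yl)oxy]benzene F6. Heating F6 in N,N-diethylaniline at about 180 °C (aromatic propargyl Claisen rearrangement, [1,5]-H shift, oxa-6π closure) should give the single possible chromene from this symmetrical phenol, returning to the route at compound 6.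

**Further compounds**

F1 | step 5 | 5,7-difluoro-2,2-dimethyl-2H-chromene-6-carbaldehyde | O=Cc1c(F)cc2OC(C)(C)C=Cc2c1F
F2 | step 5 | 2,2-dimethyl-5,7-bis(prop-2-en-1-yloxy)-2H-chromene-6-carbaldehyde | O=Cc1c(OCC=C)cc2OC(C)(C)C=Cc2c1OCC=C
F3 | step 5 | 1-[2,2-dimethyl-5,7-bis(prop-2-en-1-yloxy)-2H-chromen-6-yl]-2-methylpropan-1-ol (racemic) | CC(C)C(O)c1c(OCC=C)cc2OC(C)(C)C=Cc2c1OCC=C
F4 | step 9 | 1-{8-[(dimethylamino)methyl]-5,7-dihydroxy-2,2-dimethyl-2H-chromen-6-yl}-2-methylpropan-1-one | CC(C)C(=O)c1c(O)c(CN(C)C)c2OC(C)(C)C=Cc2c1O
F5 | step 3 | 3-chloro-3-methylbut-1-yne | CC(C)(Cl)C#C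
F6 | step 3 | 1,3-difluoro-5-[(2-methylbut-3-yn-2-yl)oxy]benzene | CC(C)(Oc1cc(F)cc(F)c1)C#C
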